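Decide first to follow one molecule of second end groups instead of the whole flask: it ends in a link, or it doesn't.

- alder: first end groups 10 mM; second end groups 1 equiv (in portions, 4); one-sided end groups 0.30 mM; run made earlier; portions every 6.0 min
- flask: first end groups 10 mM; second end groups 1.00 equiv (in portions, 4); one-sided end groups 0.200 mM; time 8.0 h; the portions of second end groups follow each other after 6.0 min, the first at the start

- alder (time / h: links / %): 0.200: 33.5; 0.417: 65.5; 1.00: 68.8; 2.50: 69.5

(standard deviation of a reading: 1 percentage point)

* at 8.0 h, what has stopped the reaction, if anything has (all of the first end groups has reacted / it is still moving / the second end groups has run out first)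
* links at 8.0 h, in percent of the first end groups charged

- a reading or a percentage of links counts all its forms, free or not
- the reaction counts as stopped when no species that holds the first end groups changes by six tenths of a point or more over the second half of the time

Read the alder run as rates, in fractions of the first end groups charged. Up to 0.200 h links grow on average at 1.68 h⁻¹, and from there to 0.417 h at 1.47 h⁻¹, a slowing of a factor 1.14 over a stretch in which portions still go in. The next stretch, to 1.00 h, gives 0.0566 h⁻¹, a factor 26.0 down. The fall of the first end groups, taken as what links leave, gives you a factor 1.54, far less than that, so I put most of the slowing down to the partner going. The last stretch gives 0.00467 h⁻¹, though its gain of 0.7 percentage points stands beside readings good to 1 point. Held to 8.0 h, even that rate adds 2.6 points.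

So you can treat second end groups as the limiting reagent and carry 69.5%, read at 2.50 h in the alder run, as the link share, the part of the charged second end groups that ends in links. This flask has less one-sided end groups, but the difference of 1 point of the first end groups is far below the shortfall of 30 points. My reckoning therefore keeps the share and gives 69.5% links.

The forecast also says the second end groups has run out first, but it puts links at 76%, within 69% to 81%, above my figure: “Less of it (0.20 mM) should waste less.”

The flask gives the second end groups has run out first, with 0% of them left, and links at 70.3%, which is a link share of 70.3%.

    first end groups + one-sided end groups → capped ends (k = 59.0 L mol⁻¹ s⁻¹)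
    second end groups → decomposed reagent (k = 0.00100 s⁻¹)
    first end groups + second end groups → links (k = 0.550 L mol⁻¹ s⁻¹)
    crystals ⇌ links, rate k4*(cs4 - [links]) while solid is left; crystals form when [links] > cs4 (solubility = 0.630 mM, k = 0.270 s⁻¹)
    2 second end groups → self-condensation product (k = 0.0970 L mol⁻¹ s⁻¹)

Now take the neighbour charged with 0.250 equiv of second end groups. The carried share gives it 17.4% links, and the neighbour holds 20.4%, a link share of 81.6%, higher than in the flask with 1.00 equiv. Its second end groups stand at 0%, and 77.6% of its first end groups remain unreacted.

The data were generated by integration for substances that don't exist, and the scatter is random.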